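Temperature separates the two flasks I am asked about, green and blue, so I want to know what a degree is worth in hours.

| flask | substrate | temperature | remark | time |
|---|---|---|---|---|
| north-west | 0.92 M | 94 °C | run made earlier |  |
| east | 1.5 M | 102 °C | run made earlier |  |
| green | 0.66 M | 90 °C |  | 10 h |
| blue | 0.66 M | 105 °C |  | 10 h |

| run | time / h | target / % |
|---|---|---|
| north-west | 0.500 | 7.7 |
| north-west | 0.833 | 11.2 |
| north-west | 1.50 | 16.1 |
| north-west | 3.00 | 23.1 |
| north-west | 6.00 | 27.6 |
| east | 0.667 | 15.8 |
| east | 1.33 | 22.1 |
| east | 2.00 | 24.5 |
| east | 3.00 | 29.8 |

(standard deviation of a reading: 1 percentage point)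

- a reading or a percentage of target counts all its forms, free or not

* the best flask by amount of target, in percent of the substrate charged; "all alike" if 1.5 percentage points covers them all (green / blue / all alike)
* amount of target at the end, in percent of the substrate charged, green
* amount of target at the end, in percent of the substrate charged, blue

Substrate is the charged reagent, hence the limiting reagent, and my ledger has 100 per cent of it to place. The first entry is target: north-west has booked 27.6% by 6.00 h, which leaves 72.4% unread, as free substrate or as something else.

To see how fast that entry fills, I replace each curve by its mean slope up to a common mark. North-west reaches 16.1% in 1.50 h and east reaches 15.8% in 0.667 h, so east climbs faster by a factor 2.21. This ratio of mean climb rates to a common mark is the clock factor s. I assume the charge does not alter it, which these two runs cannot test.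

The mean hides the bend of the curve, so I check the error at a second mark: 23.1% in 3.00 h against 22.1% in 1.33 h gives 2.16.

Scaling s by degrees, green's 10 h count as 6.73 h on the north-west clock and blue's as 29.7 h, both beyond that run's last reading. East's last reading stands at 6.62 h on that clock and holds 29.8%. So I book green near 29.8%, the reading nearest it on that clock, and blue above that.

The forecast says blue, with 27% for green and 30.5% for blue: “The result therefore depends on the plateau, not the rate”.

Green gives 32.6% and blue 41.9%, so blue is the best flask.

    substrate ⇌ target + by-product (K = 0.660 M, k = 3.30 × 10⁻⁵ s⁻¹, Ea = 117 kJ mol⁻¹, ΔH = −2.00 kJ mol⁻¹)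
    crystals ⇌ by-product, rate k2*(cs2 - [by-product]) while solid is left; crystals form when [by-product] > cs2 (solubility = 0.220 M, k = 0.00290 s⁻¹)
    substrate + target ⇌ idle adduct, settled at all times (K = 44.0 M⁻¹, ΔH = −15.0 kJ mol⁻¹)
    2 substrate → self-condensation product (k = 5.60 × 10⁻⁵ M⁻¹ s⁻¹, Ea = 79.0 kJ mol⁻¹)
    (constants at 90 °C)

At the end, self-condensation product holds 34.6% of the charge in green and 27.9% in blue. From green to blue the clock factor scales to 4.41, which shrinks green's 1.66 h to half conversion to 0.376 h; blue took 0.436 h. A flask like green kept at 65 °C has its 10 h turned by the clock into 0.567 h on the north-west clock, where north-west read 7.7% at 0.500 h, and that flask holds 5.41% target.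

(The runs come from a simulation with made-up constants.)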